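**Retrosynthetic overview**

- The strategy rests on chain carbons C1–C7, numbered from the ether oxygen. C1–C3 are three sp3 carbons ending in oxygen and leading to the E C4=C5 alkene, which is the γ,δ-unsaturated ester pattern of an orthoester Claisen product once C1 is at the ester level. The Z C6=C7 alkene is carried as an alkyne.
- Late disconnections: the O2 aroyl ester (acylation of a 1-O-alkyl-sn-glycerol whose stereocentre is bought as (R)-solketal), then the C1–O ether (Williamson alkylation), then the 6Z alkene back to the alkyne (activated zinc).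
- Key disconnection: the C2–C3 bond and the 4E alkene, by Johnson–Claisen rearrangement of (6E)-deca-1,6-dien-4-yn-3-ol. The carbinol comes from acrolein and the acetylide of (E)-hept-3-en-1-yne, made from (E)-hex-2-enal through its dibromo-olefin.
- No ring is formed in the route. The benzene ring arrives with 4-hydroxybenzoic acid, and the dioxolane of solketal is only a temporary protecting ring.

Key step: step 3

Remark: the carbinol is used as the racemate because its stereocentre is erased in the rearrangement. All compounds containing the (E,Z,E)-triene are to be handled under argon with exclusion of light.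

**Route**

Step 1
Reactants: 1 (E)-hex-2-enal
Product: 2 (3E)-1,1-dibromohepta-1,3-diene
Conditions: CBr4, PPh3, CH2Cl2, 0 °C
Reagents that add atoms: carbon tetrabromide, BrC(Br)(Br)Br
Why: Corey–Fuchs dibromo-olefination, in which the ylide formed from CBr4 and PPh3 converts the aldehyde into the 1,1-dibromoalkene without touching the E alkene; it is chosen over diazophosphonate homologation in basic methanol, which is prone to conjugate addition of methoxide to enals.

Step 2
Reactants: 2 (3E)-1,1-dibromohepta-1,3-diene, 3 acrolein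
Product: 5 (6E)-deca-1,6-dien-4-yn-3-ol (racemic), via lithium acetylide 4 (not isolated)
Conditions: n-BuLi (2.1 equiv), THF, −78 °C; then 3, −78 °C; aq. NH4Cl
Reagents that add atoms: none
Why: The second stage of the Corey–Fuchs sequence (bromine–lithium exchange, elimination and deprotonation by two equivalents of n-BuLi) gives the lithium acetylide directly, and lithium acetylides add 1,2 to acrolein at low temperature; the new carbinol centre needs no control because step 3 destroys it.

Step 3
Reactants: 5 (6E)-deca-1,6-dien-4-yn-3-ol (racemic), 6 triethyl orthoacetate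
Product: 9 ethyl (4E,8E)-dodeca-4,8-dien-6-ynoate, via mixed orthoester 7 (not isolated), via ketene acetal 8 (not isolated)
Conditions: MeC(OEt)3 (excess, as solvent), EtCO2H (cat.), 140 °C, EtOH distilled off
Reagents that add atoms: none
Why: Propionic acid catalyses exchange of one ethoxy group of 6 for the carbinol oxygen (mixed orthoester 7) and loss of ethanol to ketene acetal 8, which undergoes a concerted [3,3]-sigmatropic shift: the ketene-acetal CH2 bonds to the terminal vinyl carbon (new C2–C3 bond), the carbinol C–O bond breaks and the 4,5-alkene forms. This is the Johnson orthoester Claisen rearrangement, a reaction type established for alk-1-en-4-yn-3-ols, which give (E)-alk-4-en-6-ynoates. No ring is closed and no stereocentre is made; the racemic carbinol carbon becomes sp2. The 4E geometry follows from the chair transition state with the alkynyl substituent pseudo-equatorial. The step also needs the shift to run through the vinyl arm and not the alkynyl arm (which would give an allenyl ester): the allyl pathway uses an unstrained six-membered chair, whereas the propargyl pathway must bend the linear triple bond into the cyclic array and bond to an internal, substituted alkyne carbon, so it should be clearly slower. Carrying C6–C7 as a triple bond means that no Z alkene is exposed to the 140 °C needed, so thermal Z/E isomerisation and 1,5-hydrogen shifts are excluded, and distilling off ethanol drives both pre-equilibria.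

Step 4
Reactants: 9 ethyl (4E,8E)-dodeca-4,8-dien-6-ynoate
Product: 10 (4E,8E)-dodeca-4,8-dien-6-yn-1-ol
Conditions: LiAlH4, Et2O, 0 °C
Reagents that add atoms: none
Why: Hydride reduction of the ester to the primary alcohol; at 0 °C the conjugated dienyne, which has no propargylic hydroxyl to direct hydroalumination, is not attacked.

Step 5
Reactants: 10 (4E,8E)-dodeca-4,8-dien-6-yn-1-ol
Product: 11 (4E,8E)-dodeca-4,8-dien-6-yn-1-yl methanesulfonate
Conditions: MsCl, Et3N, CH2Cl2, 0 °C
Reagents that add atoms: methanesulfonyl chloride, CS(=O)(=O)Cl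
Why: Standard sulfonylation of a primary alcohol, which activates C1 for substitution without affecting the dienyne.

Step 6
Reactants: 11 (4E,8E)-dodeca-4,8-dien-6-yn-1-yl methanesulfonate, 12 (R)-solketal
Product: 14 (4R)-4-{[(4E,8E)-dodeca-4,8-dien-6-yn-1-yloxy]methyl}-2,2-dimethyl-1,3-dioxolane, via sodium alkoxide of solketal 13 (not isolated)
Conditions: NaH, DMF, 0 °C; then 11, rt to 50 °C
Reagents that add atoms: none
Why: Williamson ether synthesis by SN2 displacement of the unhindered primary mesylate; the stereocentre of solketal takes no part and is stable to base, so its configuration is carried over unchanged.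

Step 7
Reactants: 14 (4R)-4-{[(4E,8E)-dodeca-4,8-dien-6-yn-1-yloxy]methyl}-2,2-dimethyl-1,3-dioxolane
Product: 15 (2S)-3-[(4E,8E)-dodeca-4,8-dien-6-yn-1-yloxy]propane-1,2-diol
Conditions: 1 M aq. HCl, THF, rt
Reagents that add atoms: none
Why: Acid-catalysed hydrolysis of the isopropylidene acetal, placed before the semireduction so that only the acid-robust dienyne, and never the isomerisation-prone triene, meets aqueous acid; no bond to the stereocentre is broken.

Step 8
Reactants: 15 (2S)-3-[(4E,8E)-dodeca-4,8-dien-6-yn-1-yloxy]propane-1,2-diol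
Product: 16 (2S)-3-[(4E,6Z,8E)-dodeca-4,6,8-trien-1-yloxy]propane-1,2-diol
Conditions: Zn dust activated with Cu(OAc)2 then AgNO3, MeOH/H2O 1:1, rt to 40 °C, Ar, dark
Reagents that add atoms: none
Why: Boland-type semireduction, in which zinc activated with copper and silver transfers two hydrogens cis to a conjugated triple bond only and stops at the alkene, so the 6Z geometry results from syn addition while the flanking E alkenes are untouched; the free diol makes the substrate compatible with aqueous methanol.

Step 9
Reactants: 16 (2S)-3-[(4E,6Z,8E)-dodeca-4,6,8-trien-1-yloxy]propane-1,2-diol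
Product: 17 (2R)-1-[(tert-butyldimethylsilyl)oxy]-3-[(4E,6Z,8E)-dodeca-4,6,8-trien-1-yloxy]propan-2-ol
Conditions: TBSCl (1.05 equiv), imidazole, CH2Cl2, 0 °C
Reagents that add atoms: tert-butyldimethylsilyl chloride, CC(C)(C)[Si](C)(C)Cl
Why: Silyl ether formation, in which the bulky silyl chloride reacts much faster with the primary than with the flanked secondary hydroxyl, leaving O2 free (the descriptor changes from S to R only because the priorities change).

Step 10
Reactants: 18 4-hydroxybenzoic acid
Product: 19 tert-butyldimethylsilyl 4-[(tert-butyldimethylsilyl)oxy]benzoate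
Conditions: TBSCl (2.3 equiv), imidazole, DMF, rt
Reagents that add atoms: tert-butyldimethylsilyl chloride, CC(C)(C)[Si](C)(C)Cl
Why: Exhaustive silylation of the phenol and the carboxylic acid (silyl ether and silyl ester formation) with imidazole as base.

Step 11
Reactants: 19 tert-butyldimethylsilyl 4-[(tert-butyldimethylsilyl)oxy]benzoate
Product: 20 4-[(tert-butyldimethylsilyl)oxy]benzoyl chloride
Conditions: (COCl)2, DMF (cat.), CH2Cl2, 0 °C to rt; evaporated and used crude
Reagents that add atoms: oxalyl chloride, O=C(Cl)C(=O)Cl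
Why: Silyl esters are converted into acid chlorides by the chloroiminium salt from oxalyl chloride and DMF under neutral conditions, releasing the silyl chloride instead of HCl, so the aryl silyl ether survives.

Step 12
Reactants: 17 (2R)-1-[(tert-butyldimethylsilyl)oxy]-3-[(4E,6Z,8E)-dodeca-4,6,8-trien-1-yloxy]propan-2-ol, 20 4-[(tert-butyldimethylsilyl)oxy]benzoyl chloride
Product: 21 (2R)-1-[(tert-butyldimethylsilyl)oxy]-3-[(4E,6Z,8E)-dodeca-4,6,8-trien-1-yloxy]propan-2-yl 4-[(tert-butyldimethylsilyl)oxy]benzoate
Conditions: pyridine, DMAP (cat.), CH2Cl2, 0 °C to rt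
Reagents that add atoms: none
Why: DMAP-catalysed acylation of the secondary alcohol by the acid chloride through the acylpyridinium ion; no bond to the stereocentre is broken, so the configuration is retained, and the weakly basic medium does not cause silyl migration.

Step 13
Reactants: 21 (2R)-1-[(tert-butyldimethylsilyl)oxy]-3-[(4E,6Z,8E)-dodeca-4,6,8-trien-1-yloxy]propan-2-yl 4-[(tert-butyldimethylsilyl)oxy]benzoate
Product: 23 (2S)-1-[(4E,6Z,8E)-dodeca-4,6,8-trien-1-yloxy]-3-hydroxypropan-2-yl 4-hydroxybenzoate, via monosilyl phenol 22 (not isolated)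
Conditions: TBAF, AcOH (1:1), THF, 0 °C to rt; quick chromatography on boric-acid-treated silica
Reagents that add atoms: none
Why: Fluoride-mediated cleavage of both silicon–oxygen bonds (the aryl silyl ether first, then the primary one); buffering TBAF with acetic acid keeps the medium near neutral so that the aroyl group should stay on O2 and not migrate to the liberated primary hydroxyl.

**Compound list**

1 | (E)-hex-2-enal | CCC/C=C/C=O | starting material
2 | (3E)-1,1-dibromohepta-1,3-diene | CCC/C=C/C=C(Br)Br | intermediate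
3 | acrolein | C=CC=O | starting material
4 | lithium (3E)-hept-3-en-1-yn-1-ide (not isolated) | CCC/C=C/C#C[Li] | intermediate
5 | (6E)-deca-1,6-dien-4-yn-3-ol, racemic | C=CC(O)C#C/C=C/CCC | intermediate
6 | triethyl orthoacetate | CCOC(C)(OCC)OCC | starting material
7 | (6E)-3-(1,1-diethoxyethoxy)deca-1,6-dien-4-yne, mixed orthoester (not isolated) | CCOC(C)(OCC)OC(C=C)C#C/C=C/CCC | intermediate
8 | (6E)-3-[(1-ethoxyethenyl)oxy]deca-1,6-dien-4-yne, ketene acetal (not isolated) | C=C(OCC)OC(C=C)C#C/C=C/CCC | intermediate
9 | ethyl (4E,8E)-dodeca-4,8-dien-6-ynoate | CCOC(=O)CC/C=C/C#C/C=C/CCC | intermediate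
10 | (4E,8E)-dodeca-4,8-dien-6-yn-1-ol | OCCC/C=C/C#C/C=C/CCC | intermediate
11 | (4E,8E)-dodeca-4,8-dien-6-yn-1-yl methanesulfonate | CS(=O)(=O)OCCC/C=C/C#C/C=C/CCC | intermediate
12 | (R)-solketal, [(4R)-2,2-dimethyl-1,3-dioxolan-4-yl]methanol | OC[C@@H]1COC(C)(C)O1 | starting material
13 | sodium [(4R)-2,2-dimethyl-1,3-dioxolan-4-yl]methanolate (not isolated) | [Na+].[O-]C[C@@H]1COC(C)(C)O1 | intermediate
14 | (4R)-4-{[(4E,8E)-dodeca-4,8-dien-6-yn-1-yloxy]methyl}-2,2-dimethyl-1,3-dioxolane | CCC/C=C/C#C/C=C/CCCOC[C@@H]1COC(C)(C)O1 | intermediate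
15 | (2S)-3-[(4E,8E)-dodeca-4,8-dien-6-yn-1-yloxy]propane-1,2-diol | CCC/C=C/C#C/C=C/CCCOC[C@@H](O)CO | intermediate
16 | (2S)-3-[(4E,6Z,8E)-dodeca-4,6,8-trien-1-yloxy]propane-1,2-diol | CCC/C=C/C=C\C=C\CCCOC[C@@H](O)CO | intermediate
17 | (2R)-1-[(tert-butyldimethylsilyl)oxy]-3-[(4E,6Z,8E)-dodeca-4,6,8-trien-1-yloxy]propan-2-ol | CCC/C=C/C=C\C=C\CCCOC[C@@H](O)CO[Si](C)(C)C(C)(C)C | intermediate
18 | 4-hydroxybenzoic acid | O=C(O)c1ccc(O)cc1 | starting material
19 | tert-butyldimethylsilyl 4-[(tert-butyldimethylsilyl)oxy]benzoate | CC(C)(C)[Si](C)(C)OC(=O)c1ccc(O[Si](C)(C)C(C)(C)C)cc1 | intermediate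
20 | 4-[(tert-butyldimethylsilyl)oxy]benzoyl chloride | CC(C)(C)[Si](C)(C)Oc1ccc(C(=O)Cl)cc1 | intermediate
21 | (2R)-1-[(tert-butyldimethylsilyl)oxy]-3-[(4E,6Z,8E)-dodeca-4,6,8-trien-1-yloxy]propan-2-yl 4-[(tert-butyldimethylsilyl)oxy]benzoate | CCC/C=C/C=C\C=C\CCCOC[C@H](CO[Si](C)(C)C(C)(C)C)OC(=O)c1ccc(O[Si](C)(C)C(C)(C)C)cc1 | intermediate
22 | (2R)-1-[(tert-butyldimethylsilyl)oxy]-3-[(4E,6Z,8E)-dodeca-4,6,8-trien-1-yloxy]propan-2-yl 4-hydroxybenzoate (not isolated) | CCC/C=C/C=C\C=C\CCCOC[C@H](CO[Si](C)(C)C(C)(C)C)OC(=O)c1ccc(O)cc1 | intermediate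
23 | (2S)-1-[(4E,6Z,8E)-dodeca-4,6,8-trien-1-yloxy]-3-hydroxypropan-2-yl 4-hydroxybenzoate | CCC/C=C/C=C\C=C\CCCOC[C@H](CO)OC(=O)c1ccc(O)cc1 | target

**Step count**

Total step count: 13.
Longest linear sequence: 11 steps (steps 1 to 9, then 12 and 13). The two-step benzoate branch (steps 10 and 11) joins at step 12.

**Steps most likely to fail**

Step 3. The dienynol may oligomerise or decompose at 140 °C, acid may ionise the doubly activated carbinol, or the shift may run in part through the alkynyl arm to an allenyl ester. The fallback forms the C5–C6 bond by Sonogashira coupling instead of the C2–C3 bond by rearrangement. It sets out from 2: treatment with n-BuLi (2 equiv, THF, −78 °C) and quench of acetylide 4 with aqueous NH4Cl instead of acrolein would give (3E)-hept-3-en-1-yne F1, kept as a solution because of its volatility. Commercial pent-4-yn-1-ol would be converted into (4E)-5-iodopent-4-en-1-ol F2 by hydrozirconation (hydroxyl first capped with one equivalent of DIBAL-H, then Cp2Zr(H)Cl generated from Cp2ZrCl2 and DIBAL-H) followed by iodinolysis with I2. Coupling of F1 with F2 using Pd(PPh3)4 (zerovalent palladium, catalytic), CuI and Et2NH in THF at rt should give the dienynol directly, and the route is rejoined at 10.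

Step 8. The heterogeneous reduction may stall, over-reduce, or isomerise the new Z alkene on the metal surface, giving triene isomers that are hard to separate. The fallback makes the 6Z alkene by stereospecific cross-coupling rather than by reduction. It sets out from 2 and 12:
- From 2, palladium-catalysed hydrogenolysis of the bromine trans to the chain (Bu3SnH, Pd(PPh3)4 cat., benzene, rt) would give (1Z,3E)-1-bromohepta-1,3-diene F3.
- From 12, alkylation through alkoxide 13 (NaH, DMF, pent-4-yn-1-yl methanesulfonate) would give (4R)-2,2-dimethyl-4-[(pent-4-yn-1-yloxy)methyl]-1,3-dioxolane F4.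
- Hydroboration of F4 with pinacolborane (Cp2Zr(H)Cl cat., Et3N, 60 °C) would give 2-[(1E)-5-{[(4R)-2,2-dimethyl-1,3-dioxolan-4-yl]methoxy}pent-1-en-1-yl]-4,4,5,5-tetramethyl-1,3,2-dioxaborolane F5.
- Suzuki–Miyaura coupling of F3 with F5 (Pd(PPh3)4, aq. NaOH, THF, rt), which proceeds with retention at both alkenyl carbons, would give (4R)-4-{[(4E,6Z,8E)-dodeca-4,6,8-trien-1-yloxy]methyl}-2,2-dimethyl-1,3-dioxolane F6.
- Brief hydrolysis of F6 (AcOH/H2O 4:1, rt) comes back to the route at 16.

Step 13. The aroyl group may migrate from O2 to the liberated primary hydroxyl under fluoride or on silica, or the ester may be partly cleaved. The fallback carries the primary hydroxyl as a levulinate, which hydrazine removes by cyclisation under buffered, fluoride-free conditions, and unmasks the phenol while the primary oxygen is still blocked. It sets out from 16: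
- Selective primary acylation (levulinic acid, N,N'-diisopropylcarbodiimide, DMAP cat., CH2Cl2, −20 °C) would give (2R)-3-[(4E,6Z,8E)-dodeca-4,6,8-trien-1-yloxy]-2-hydroxypropyl 4-oxopentanoate F7.
- Acylation with 20 as in step 12 would give (2R)-1-[(4E,6Z,8E)-dodeca-4,6,8-trien-1-yloxy]-3-[(4-oxopentanoyl)oxy]propan-2-yl 4-[(tert-butyldimethylsilyl)oxy]benzoate F8.
- TBAF/AcOH in THF at 0 °C would cleave the aryl silyl ether to give (2R)-1-[(4E,6Z,8E)-dodeca-4,6,8-trien-1-yloxy]-3-[(4-oxopentanoyl)oxy]propan-2-yl 4-hydroxybenzoate F9. No free aliphatic hydroxyl is present at this stage, so nothing can migrate.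
- Hydrazine acetate in pyridine/AcOH at 0 °C under argon would then remove the levulinate and come back to the route at 23.

**Further compounds**

F1 | step 3 | (3E)-hept-3-en-1-yne | CCC/C=C/C#C
F2 | step 3 | (4E)-5-iodopent-4-en-1-ol | OCCC/C=C/I
F3 | step 8 | (1Z,3E)-1-bromohepta-1,3-diene | CCC/C=C/C=C\Br
F4 | step 8 | (4R)-2,2-dimethyl-4-[(pent-4-yn-1-yloxy)methyl]-1,3-dioxolane | C#CCCCOC[C@@H]1COC(C)(C)O1
F5 | step 8 | 2-[(1E)-5-{[(4R)-2,2-dimethyl-1,3-dioxolan-4-yl]methoxy}pent-1-en-1-yl]-4,4,5,5-tetramethyl-1,3,2-dioxaborolane | CC1(C)OB(/C=C/CCCOC[C@@H]2COC(C)(C)O2)OC1(C)C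
F6 | step 8 | (4R)-4-{[(4E,6Z,8E)-dodeca-4,6,8-trien-1-yloxy]methyl}-2,2-dimethyl-1,3-dioxolane | CCC/C=C/C=C\C=C\CCCOC[C@@H]1COC(C)(C)O1
F7 | step 13 | (2R)-3-[(4E,6Z,8E)-dodeca-4,6,8-trien-1-yloxy]-2-hydroxypropyl 4-oxopentanoate | CCC/C=C/C=C\C=C\CCCOC[C@@H](O)COC(=O)CCC(C)=O
F8 | step 13 | (2R)-1-[(4E,6Z,8E)-dodeca-4,6,8-trien-1-yloxy]-3-[(4-oxopentanoyl)oxy]propan-2-yl 4-[(tert-butyldimethylsilyl)oxy]benzoate | CCC/C=C/C=C\C=C\CCCOC[C@H](COC(=O)CCC(C)=O)OC(=O)c1ccc(O[Si](C)(C)C(C)(C)C)cc1
F9 | step 13 | (2R)-1-[(4E,6Z,8E)-dodeca-4,6,8-trien-1-yloxy]-3-[(4-oxopentanoyl)oxy]propan-2-yl 4-hydroxybenzoate | CCC/C=C/C=C\C=C\CCCOC[C@H](COC(=O)CCC(C)=O)OC(=O)c1ccc(O)cc1
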